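**Strategy.** Both decalin units come from one allyl-decalin hydrocarbon. Cross-metathesis joins it to two C5 lactones, followed by esterification and a final oxidation. The plan rests on cutting ring A (C1–C5, C10; labdane numbering) at C3–C4 and C5–C10. With an enol ether at C2 and a formyl group on C4, this ring is a [4+2] retron in which each quaternary carbon (C4, C10) bonds to a non-quaternary partner. One intramolecular Diels–Alder reaction closes rings A and B and sets C4, C5 and C10 from C9 alone. Its precursor is an open-chain pentaenal whose C4–C10 backbone with C17–C19 is geranic acid. C9 comes from an auxiliary-controlled deconjugative allylation.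

Key step: step 9

Remark: labdane numbering is used for all intermediates. The extra terminal carbon of the allyl group is called C13′ and leaves as ethene in steps 13 and 14. Isomerically pure (E)-geranic acid is assumed to be purchasable.

Step 1
Reactants: 1 (E)-geranic acid; 2 (S)-4-benzyl-1,3-oxazolidin-2-one
Product: 4 (S)-4-benzyl-3-[(E)-geranoyl]oxazolidin-2-one, via mixed pivalic anhydride 3 (not isolated)
Conditions: PivCl, Et3N, THF, −20 °C; then LiCl, 2, −20 °C → rt
Reagents that add atoms: pivaloyl chloride, CC(C)(C)C(=O)Cl (its acyl group is carried only by intermediate 3)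
Why: N-Acylation of the oxazolidinone through the mixed pivalic anhydride (LiCl-assisted) should proceed without E/Z scrambling of the enoate, whose geometry later decides which γ-hydrogen is removed.

Step 2
Reactants: 4 (S)-4-benzyl-3-[(E)-geranoyl]oxazolidin-2-one
Product: 6 (S)-4-benzyl-3-[(2S)-2-allyl-7-methyl-3-methylideneoct-6-enoyl]oxazolidin-2-one, via sodium Z(O)-dienolate 5 (not isolated)
Conditions: NaHMDS, THF, −78 °C; allyl iodide, −78 → −40 °C
Reagents that add atoms: allyl iodide, C=CCI; NaHMDS, C[Si](C)(C)[N-][Si](C)(C)C.[Na+] (sodium of intermediate 5 only)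
Why: Evans-type deconjugative α-alkylation: the base should take a hydrogen from the C17 methyl group, which lies cis to the carbonyl group, and the chelated Z(O)-dienolate 5 should be allylated at C9 on the face opposite to the benzyl group, which sets (9S) and leaves the C8=C17 methylidene group.

Step 3
Reactants: 6 allylated imide
Product: 7 (2S)-2-allyl-7-methyl-3-methylideneoct-6-en-1-ol
Conditions: LiBH4, MeOH (1 equiv), Et2O, 0 °C
Reagents that add atoms: none
Why: Reductive cleavage of the imide by LiBH4 should free the primary alcohol (C10) and the recoverable auxiliary without touching C9 or the alkenes.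

Step 4
Reactants: 7 (2S)-2-allyl-7-methyl-3-methylideneoct-6-en-1-ol
Product: 8 (2S)-2-allyl-7-methyl-3-methylideneoct-6-enal
Conditions: Dess–Martin periodinane, NaHCO3, CH2Cl2, 0 °C; used at once
Reagents that add atoms: none
Why: Buffered Dess–Martin oxidation is neutral and fast, so the α-branched β,γ-unsaturated aldehyde should form without epimerisation at C9 or conjugation of C8=C17.

Step 5
Reactants: 8 (2S)-2-allyl-7-methyl-3-methylideneoct-6-enal
Product: 9 (4S)-4-ethynyl-9-methyl-5-methylidenedeca-1,8-diene
Conditions: TMSCHN2, n-BuLi, THF, −78 °C; 8, −78 °C → rt; H2O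
Reagents that add atoms: (trimethylsilyl)diazomethane, C[Si](C)(C)C=[N+]=[N-]
Why: Colvin rearrangement: addition of the lithiated diazo compound at −78 °C, loss of silanolate and N2, and a 1,2-hydrogen shift in the alkylidene carbene should give the terminal alkyne (new carbon = C1) faster than the aldehyde can enolise.

Step 6
Reactants: 9 (4S)-4-ethynyl-9-methyl-5-methylidenedeca-1,8-diene
Product: 11 (1E,3S)-3-allyl-1-iodo-2,8-dimethyl-4-methylidenenona-1,7-diene, via (E)-alkenyldimethylalane 10 (not isolated)
Conditions: Me3Al, Cp2ZrCl2 (cat.), CH2Cl2, 0 °C → rt; then I2, THF, −30 °C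
Reagents that add atoms: trimethylaluminium, C[Al](C)C; iodine, II
Why: Negishi zirconium-catalysed methylalumination adds CH3 (C20) to C10 and aluminium to C1 in a syn fashion and iodinolysis keeps the geometry, so that C9 ends up trans to iodine, while the alkenes are much less reactive than the terminal alkyne.

Step 7
Reactants: 11 (E)-vinyl iodide
Product: 13 (2E,7S,8E)-7-allyl-9-iodo-2,8-dimethyl-6-methylidenenona-2,8-dienal, via (E)-allylic alcohol 12 (not isolated)
Conditions: SeO2 (cat.), t-BuOOH, salicylic acid (cat.), CH2Cl2, 0 °C → rt; crude, MnO2, CH2Cl2, rt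
Reagents that add atoms: tert-butyl hydroperoxide, CC(C)(C)OO; selenium dioxide (oxygen carrier), O=[Se]=O
Why: Riley allylic oxidation (ene reaction then [2,3]-shift) should pick the most electron-rich, trisubstituted C4=C5 alkene and its E-methyl group (C18), and MnO2 oxidises only the resulting allylic alcohol 12 to the E-enal.

Step 8
Reactants: 13 iodo enal
Product: 14 (2E,7S,8E)-7-allyl-10-ethoxy-2,8-dimethyl-6-methylideneundeca-2,8,10-trienal
Conditions: CH2=C(OEt)SnBu3, Pd2(dba)3 (cat.), AsPh3, NMP, rt; Et3N-deactivated silica
Reagents that add atoms: tributyl(1-ethoxyvinyl)stannane, C=C(OCC)[Sn](CCCC)(CCCC)CCCC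
Why: Stille coupling is neutral, keeps the alkene geometry and tolerates the enal, and the E geometry of the iodide keeps the pendant alkenes out of reach of the vinylpalladium centre.

Step 9
Reactants: 14 ethoxydiene enal
Product: 16 2-oxo-14,15,16-trinorlabda-8(17),12-dien-18-al (trans-decalin; 4α-CHO 5α-H 9α-H 10β-CH3), via enol ether cycloadduct 15 (not isolated)
Conditions: Me2AlCl (1.5 equiv), CH2Cl2 (0.005 M), −78 → −20 °C; then 1 M HCl, THF, 0 °C
Reagents that add atoms: water, O
Why: Me2AlCl binds the formyl oxygen, lowers the LUMO of the (E)-2-methylenal and lets it add suprafacially to the s-cis diene, which the 2-ethoxy group makes more accessible (A1,3 strain with the C20 methyl group destabilises the s-trans form), in a concerted asynchronous intramolecular [4+2] cycloaddition that forms C3–C4 and C5–C10 together. The closest known reaction type is the alkylaluminium-chloride-promoted type 1 intramolecular Diels–Alder reaction of (E)-2-methyl-2,8,10-undecatrienals to trans-fused octalin carbaldehydes. Ring A (C1–C5, C10) closes as the new cyclohexene of the cycloaddition, and ring B (C5–C10) closes at the same moment through the four-atom tether C6–C9 in a chair-like fold. C4 and C5 follow from the E geometry of the enal and from the endo position of the aluminium-bound formyl group, which puts the tether exo, gives the trans ring fusion and places CHO α (equatorial) on C4. C10 follows from the E geometry of C1=C10 (tether outside, methyl inside) and from C9, whose allyl group should take the pseudo-equatorial position anti to the forming C5–C10 bond, so that only one diene face is attacked. The step needs endo over exo and one diene face over the other, no other alkene competes because C8=C17 and the allyl group are unactivated and too close to the diene, and the acid work-up turns enol ether 15 into ketone 16, so that ring A keeps no C=C bond that would have to be hydrogenated beside the other alkenes.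

Step 10
Reactants: 16 keto aldehyde
Product: 18 (5S,9S,10S)-14,15,16-trinorlabda-8(17),12-diene (9β-allyl decalin), via bis-hydrazone 17 (not isolated)
Conditions: N2H4·H2O, diethylene glycol, 130 °C; then KOH, 200 °C
Reagents that add atoms: hydrazine, NN (nitrogen is carried only by intermediate 17)
Why: Wolff–Kishner reduction (Huang-Minlon form) takes the unhindered C2 ketone and the non-enolisable C18 aldehyde to CH2 and CH3 through bis-hydrazone 17, which erases the C4 stereocentre, while the isolated alkenes should not be isomerised by KOH in glycol.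

Step 11
Reactants: 19 (R)-3-hydroxy-γ-butyrolactone
Product: 21 (3,4-trans,4R)-3-(dimethylaminomethyl)-4-hydroxydihydrofuran-2(3H)-one, via dilithio dianion 20 (not isolated)
Conditions: LDA (2.2 equiv), THF, −78 °C; CH2=NMe2+ I−, −78 → −20 °C; AcOH
Reagents that add atoms: Eschenmoser's salt, C=[N+](C)C.[I-]; LDA, CC(C)[N-]C(C)C.[Li+] (lithium of intermediate 20 only)
Why: Alkylation of a β-hydroxy lactone dianion (Fráter–Seebach type) in its Mannich variant: the oxido group is too poor a leaving group for β-elimination and directs the iminium ion to the opposite face, and C14 is untouched.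

Step 12
Reactants: 21 amino lactone
Product: 23 (R)-4-hydroxy-3-methylidenedihydrofuran-2(3H)-one, via trimethylammonium iodide 22 (not isolated)
Conditions: MeI, MeOH, rt; then NaHCO3, CH2Cl2/H2O, rt
Reagents that add atoms: iodomethane, CI (carried only by intermediate 22)
Why: Eschenmoser methylenation: exhaustive methylation and mild-base E1cB (Hofmann-type) elimination expel trimethylamine, a far better leaving group than the C14 hydroxyl group.

Step 13
Reactants: 18 allyl decalin; 23 (R)-hydroxy methylidene lactone
Product: 24 (12E,14R)-14-hydroxylabda-8(17),12-dien-16,15-olide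
Conditions: Hoveyda–Grubbs II (10 mol %), 2,6-dichloro-1,4-benzoquinone (20 mol %), 23 (3 equiv), CH2Cl2, 40 °C
Reagents that add atoms: none
Why: Olefin cross-metathesis of a terminal (type I) alkene with a 1,1-disubstituted α-methylene lactone should give the more stable E-alkylidene lactone, the quinone suppresses ruthenium hydride isomerisation, and the hindered C8=C17 group does not take part.

Step 14
Reactants: 18 allyl decalin; 25 α-methylene-γ-butyrolactone
Product: 26 (12E)-labda-8(17),12-dien-16,15-olide
Conditions: Hoveyda–Grubbs II (5 mol %), 2,6-dichloro-1,4-benzoquinone (10 mol %), 25 (5 equiv), CH2Cl2, 40 °C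
Reagents that add atoms: none
Why: The same cross-metathesis of a terminal alkene with an α-methylene lactone should give the E-alkylidene lactone, with the quinone preventing migration of the exocyclic double bond into the lactone ring.

Step 15
Reactants: 26 E-alkylidene lactone
Product: 29 (12E)-15-(triethylsilyloxy)labda-8(17),12-dien-16-oic acid, via lithium hydroxy carboxylate 27 (not isolated), via bis-silyl compound 28 (not isolated)
Conditions: LiOH, THF/H2O, rt; evaporate; TESCl, imidazole, DMF, 0 °C; then MeOH/H2O, pH 6 buffer, 0 °C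
Reagents that add atoms: lithium hydroxide, [Li+].[OH-]; chlorotriethylsilane, CC[Si](Cl)(CC)CC
Why: Saponification, exhaustive silylation and selective solvolysis of the much more labile silyl ester keep the γ-hydroxy acid from closing back to the lactone and do not touch the E-alkene.

Step 16
Reactants: 29 silyloxy acid; 24 (14R)-alcohol
Product: 31 15-O-triethylsilyl dimer ester, via mixed trichlorobenzoic anhydride 30 (not isolated)
Conditions: 2,4,6-Cl3C6H2COCl, Et3N, toluene, rt; then 24, DMAP, 0 °C → rt
Reagents that add atoms: 2,4,6-trichlorobenzoyl chloride, O=C(Cl)c1c(Cl)cc(Cl)cc1Cl (carried only by intermediate 30)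
Why: Yamaguchi esterification activates the hindered α-branched enoic acid as mixed anhydride 30 and acylates O14 without breaking the C14–O bond, so that (14R) is retained.

Step 17
Reactants: 31 silyl-protected dimer ester
Product: 32 CNP0274315.1
Conditions: (COCl)2, DMSO, CH2Cl2, −78 → −40 °C; Et3N, −78 → 0 °C
Reagents that add atoms: none
Why: Swern oxidation applied directly to a primary triethylsilyl ether (oxidative desilylation) should give the β,γ-unsaturated aldehyde without ever freeing the γ-hydroxy ester, which could lactonise and expel the alcohol half.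

**Compound list**

1 | (E)-geranic acid | CC(C)=CCC/C(C)=C/C(=O)O | starting material
2 | (S)-4-benzyl-1,3-oxazolidin-2-one | O=C1OC[C@H](Cc2ccccc2)N1 | starting material
3 | geranic pivalic mixed anhydride | CC(C)=CCC/C(C)=C/C(=O)OC(=O)C(C)(C)C | intermediate
4 | (S)-4-benzyl-3-[(E)-geranoyl]oxazolidin-2-one | CC(C)=CCC/C(C)=C/C(=O)N1[C@@H](Cc2ccccc2)COC1=O | intermediate
5 | sodium Z(O)-dienolate of 4 | C=C(CCC=C(C)C)/C=C(\[O-])N1[C@@H](Cc2ccccc2)COC1=O.[Na+] | intermediate
6 | (S)-4-benzyl-3-[(2S)-2-allyl-7-methyl-3-methylideneoct-6-enoyl]oxazolidin-2-one | O=C([C@@H](CC=C)C(=C)CCC=C(C)C)N1[C@@H](Cc2ccccc2)COC1=O | intermediate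
7 | (2S)-2-allyl-7-methyl-3-methylideneoct-6-en-1-ol | OC[C@@H](CC=C)C(=C)CCC=C(C)C | intermediate
8 | (2S)-2-allyl-7-methyl-3-methylideneoct-6-enal | O=C[C@@H](CC=C)C(=C)CCC=C(C)C | intermediate
9 | (4S)-4-ethynyl-9-methyl-5-methylidenedeca-1,8-diene | C#C[C@@H](CC=C)C(=C)CCC=C(C)C | intermediate
10 | (E)-alkenyldimethylalane from 9 | C[Al](C)/C=C(\C)[C@@H](CC=C)C(=C)CCC=C(C)C | intermediate
11 | (1E,3S)-3-allyl-1-iodo-2,8-dimethyl-4-methylidenenona-1,7-diene | I/C=C(\C)[C@@H](CC=C)C(=C)CCC=C(C)C | intermediate
12 | (2E,7S,8E)-7-allyl-9-iodo-2,8-dimethyl-6-methylidenenona-2,8-dien-1-ol | I/C=C(\C)[C@@H](CC=C)C(=C)CC/C=C(\C)CO | intermediate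
13 | (2E,7S,8E)-7-allyl-9-iodo-2,8-dimethyl-6-methylidenenona-2,8-dienal | I/C=C(\C)[C@@H](CC=C)C(=C)CC/C=C(\C)C=O | intermediate
14 | (2E,7S,8E)-7-allyl-10-ethoxy-2,8-dimethyl-6-methylideneundeca-2,8,10-trienal | C=C(OCC)/C=C(\C)[C@@H](CC=C)C(=C)CC/C=C(\C)C=O | intermediate
15 | 2-ethoxy-14,15,16-trinorlabda-1,8(17),12-trien-18-al (4α-CHO, 5α-H, 9α-H, 10β-CH3) | C=C1CC[C@H]2[C@](C)(C=O)CC(OCC)=C[C@]2(C)[C@H]1CC=C | intermediate
16 | 2-oxo-14,15,16-trinorlabda-8(17),12-dien-18-al (4α-CHO, 5α-H, 9α-H, 10β-CH3) | C=C1CC[C@H]2[C@](C)(C=O)CC(=O)C[C@]2(C)[C@H]1CC=C | intermediate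
17 | bis-hydrazone of 16 | C=C1CC[C@H]2[C@](C)(C=NN)CC(=NN)C[C@]2(C)[C@H]1CC=C | intermediate
18 | (5S,9S,10S)-14,15,16-trinorlabda-8(17),12-diene | C=C1CC[C@H]2C(C)(C)CCC[C@]2(C)[C@H]1CC=C | intermediate
19 | (R)-3-hydroxy-γ-butyrolactone | O[C@H]1COC(=O)C1 | starting material
20 | dilithio dianion of 19 | [Li+].[Li+].[O-][C@H]1COC([O-])=C1 | intermediate
21 | (3,4-trans,4R)-3-(dimethylaminomethyl)-4-hydroxydihydrofuran-2(3H)-one | O[C@H]1COC(=O)[C@@H]1CN(C)C | intermediate
22 | trimethylammonium iodide from 21 | O[C@H]1COC(=O)[C@@H]1C[N+](C)(C)C.[I-] | intermediate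
23 | (R)-4-hydroxy-3-methylidenedihydrofuran-2(3H)-one | O[C@H]1COC(=O)C1=C | intermediate
24 | (12E,14R)-14-hydroxylabda-8(17),12-dien-16,15-olide | O[C@H]1COC(=O)/C1=C/C[C@H]1C(=C)CC[C@H]2C(C)(C)CCC[C@]12C | intermediate
25 | α-methylene-γ-butyrolactone | C=C1CCOC1=O | starting material
26 | (12E)-labda-8(17),12-dien-16,15-olide | C=C1CC[C@H]2C(C)(C)CCC[C@]2(C)[C@H]1C/C=C1\CCOC1=O | intermediate
27 | lithium (12E)-15-hydroxylabda-8(17),12-dien-16-oate | C=C1CC[C@H]2C(C)(C)CCC[C@]2(C)[C@H]1C/C=C(\CCO)C(=O)[O-].[Li+] | intermediate
28 | triethylsilyl (12E)-15-(triethylsilyloxy)labda-8(17),12-dien-16-oate | C=C1CC[C@H]2C(C)(C)CCC[C@]2(C)[C@H]1C/C=C(\CCO[Si](CC)(CC)CC)C(=O)O[Si](CC)(CC)CC | intermediate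
29 | (12E)-15-(triethylsilyloxy)labda-8(17),12-dien-16-oic acid | C=C1CC[C@H]2C(C)(C)CCC[C@]2(C)[C@H]1C/C=C(\CCO[Si](CC)(CC)CC)C(=O)O | intermediate
30 | mixed anhydride of 29 with 2,4,6-trichlorobenzoic acid | C=C1CC[C@H]2C(C)(C)CCC[C@]2(C)[C@H]1C/C=C(\CCO[Si](CC)(CC)CC)C(=O)OC(=O)c1c(Cl)cc(Cl)cc1Cl | intermediate
31 | ester of 29 with O14 of 24 (15-O-triethylsilyl dimer) | C=C1CC[C@H]2C(C)(C)CCC[C@]2(C)[C@H]1C/C=C(\CCO[Si](CC)(CC)CC)C(=O)O[C@H]1COC(=O)/C1=C/C[C@H]1C(=C)CC[C@H]2C(C)(C)CCC[C@]12C | intermediate
32 | CNP0274315.1 | C=C1CC[C@H]2C(C)(C)CCC[C@]2(C)[C@H]1C/C=C(\CC=O)C(=O)O[C@H]1COC(=O)/C1=C/C[C@H]1C(=C)CC[C@H]2C(C)(C)CCC[C@]12C | target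

**Total step count:** 17. **Longest linear sequence:** 14 (steps 1–10, 14, 15, 16, 17).

**Steps most likely to fail**

1. **Step 9.**
   - The C5–C10 bond must form at the doubly substituted diene terminus against the natural polarity of the diene. The cycloaddition may therefore be slower than Lewis-acid-induced loss of the enol ether, and endo/exo and facial selectivity may be only modest.
   - The fallback makes the dienophile cationic and sets out from 13. Trimethyl orthoformate and PPTS in methanol should give the dimethyl acetal F1. Stille coupling as in step 8 should then give the ethoxydiene acetal F2.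
   - Catalytic TMSOTf with 2,6-di-tert-butylpyridine in CH2Cl2 at −78 °C should ionise the acetal reversibly. This triggers an ionic intramolecular Diels–Alder reaction, which again forms C3–C4 and C5–C10 together, to the acetal cycloadduct F3.
   - 1 M HCl in THF then cleaves enol ether and acetal, and the route is rejoined at 16.

2. **Step 13.**
   - Ruthenium hydride isomerisation of the allylic alcohol unit, slow turnover at the hindered 1,1-disubstituted alkene next to the carbinol, and poor E/Z control may all lower the outcome.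
   - The fallback reverses the order of bond formation and sets out from 29 (activated as 30) and 23. Yamaguchi esterification as in step 16 should give the acylated methylidene lactone F4, whose carbinol can no longer be isomerised.
   - Cross-metathesis of F4 with 18 under the conditions of step 14 forms the C12=C13 bond of the lactone half last and comes back to the route at 31.

3. **Step 2.**
   - γ-Deprotonation may also occur at C7 and lead to the Δ7 isomer. γ-Allylation or eroded facial selectivity may add to this.
   - The fallback separates deconjugation from alkylation and sets out from 1. Double deprotonation with LDA and kinetic α-protonation at −78 °C should give 7-methyl-3-methylideneoct-6-enoic acid F5, which is freed of its double-bond isomers at this cheap stage.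
   - Its mixed pivalic anhydride F6 acylates 2 to the β,γ-unsaturated imide F7, whose only acidic position is C9. NaHMDS then gives dienolate 5 by plain α-deprotonation, and allyl iodide leads back to 6.

**Further compounds**

F1 | step 9 | (1E,3S,7E)-3-allyl-1-iodo-9,9-dimethoxy-2,8-dimethyl-4-methylidenenona-1,7-diene | I/C=C(\C)[C@@H](CC=C)C(=C)CC/C=C(\C)C(OC)OC
F2 | step 9 | dimethyl acetal of 14 | C=C(OCC)/C=C(\C)[C@@H](CC=C)C(=C)CC/C=C(\C)C(OC)OC
F3 | step 9 | 2-ethoxy-18,18-dimethoxy-14,15,16-trinorlabda-1,8(17),12-triene (5α-H, 9α-H, 10β-CH3) | C=C1CC[C@H]2[C@](C)(C(OC)OC)CC(OCC)=C[C@]2(C)[C@H]1CC=C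
F4 | step 13 | ester of 29 with the hydroxyl group of 23 | C=C1CC[C@H]2C(C)(C)CCC[C@]2(C)[C@H]1C/C=C(\CCO[Si](CC)(CC)CC)C(=O)O[C@H]1COC(=O)C1=C
F5 | step 2 | 7-methyl-3-methylideneoct-6-enoic acid | C=C(CCC=C(C)C)CC(=O)O
F6 | step 2 | mixed pivalic anhydride of F5 | C=C(CCC=C(C)C)CC(=O)OC(=O)C(C)(C)C
F7 | step 2 | (S)-4-benzyl-3-(7-methyl-3-methylideneoct-6-enoyl)oxazolidin-2-one | C=C(CCC=C(C)C)CC(=O)N1[C@@H](Cc2ccccc2)COC1=O
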